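**Strategy.** The saturated ring (C1–C4 plus C4a/C8a of ring A) is traced back to a cyclobutane that holds only C1–C4: a 1,2-diaryl-3,4-dimethylcyclobutan-1-ol, built by keteniminium–(E)-2-butene [2+2] cycloaddition and aryl Grignard addition. One oxidation cleaves the strained bis-benzylic C1–C4 bond. The C1 benzylic cation then closes onto C8a of the new aryl ketone ring, so the four-membered ring grows by the two arene carbons into the 4-aryl-1-tetralone. The carbinol and aryl-bearing cyclobutane stereocentres are erased, so all diastereomers converge; only the trans-dimethyl pair (C2, C3), set with a trans-2,5-dimethylpyrrolidine auxiliary, is carried through. Hydrogenolysis of the C4 ketone finishes.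

Key step: step 4

The auxiliary is taken as whichever enantiomer directs (E)-but-2-ene to the keteniminium face that gives the (3R,4R)-cyclobutanone.

Step 1
Reactants: 1 2-(3,4-dimethoxyphenyl)acetyl chloride; 2 enantiopure trans-2,5-dimethylpyrrolidine
Product: 3 2-(3,4-dimethoxyphenyl)-1-(trans-2,5-dimethylpyrrolidin-1-yl)ethan-1-one
Conditions: aq. NaOH, CH2Cl2, 0 °C → rt
Reagents that add atoms: none
Why: Schotten–Baumann N-acylation of the secondary amine, in which no stereocentre is touched.

Step 2
Reactants: 3 2-(3,4-dimethoxyphenyl)-1-(trans-2,5-dimethylpyrrolidin-1-yl)ethan-1-one; 4 (E)-but-2-ene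
Product: 7 (2R,3R,4R)-2-(3,4-dimethoxyphenyl)-3,4-dimethylcyclobutan-1-one, via keteniminium triflate 5 (not isolated), via cyclobutaniminium triflate 6 (not isolated)
Conditions: Tf2O, 2,4,6-collidine, (E)-but-2-ene (excess), ClCH2CH2Cl, sealed tube, −20 → 60 °C; then H2O, 60 °C
Reagents that add atoms: water, O
Why: Keteniminium–alkene [2+2] cycloaddition followed by iminium hydrolysis, in which suprafacial addition to the (E)-alkene sets the trans-3,4-dimethyl pair, the trans-2,5-dimethylpyrrolidine enantiomer selected for ketone 7 blocks one face of the keteniminium C=C and so fixes C3 as R, and the epimerisable C2 and C4 settle trans to their neighbours.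

Step 3
Reactants: 7 (2R,3R,4R)-2-(3,4-dimethoxyphenyl)-3,4-dimethylcyclobutan-1-one; 8 (3,4-dimethoxyphenyl)magnesium bromide
Product: 9 (1R,2R,3R,4R)-1,2-bis(3,4-dimethoxyphenyl)-3,4-dimethylcyclobutan-1-ol
Conditions: LaCl3·2LiCl, THF, −78 → 0 °C; then H2O
Reagents that add atoms: none
Why: Lanthanum-assisted 1,2-addition of the aryl Grignard reagent to the strained ketone should outrun enolisation, the aryl group entering anti to the C2 aryl and C4 methyl groups to set C1, whose configuration (like that of C2) is erased in step 4.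

Step 4
Reactants: 9 (1R,2R,3R,4R)-1,2-bis(3,4-dimethoxyphenyl)-3,4-dimethylcyclobutan-1-ol
Product: 11 (2R,3S,4R)-4-(3,4-dimethoxyphenyl)-6,7-dimethoxy-2,3-dimethyl-3,4-dihydronaphthalen-1(2H)-one, via γ-keto benzylic cation 10 (not isolated)
Conditions: PhI(OCOCF3)2 (1.05 equiv, slow addition), (CF3)2CHOH/CH2Cl2 (1:1), −20 °C → rt
Reagents that add atoms: none
Why: One-electron oxidation of a dimethoxyaryl ring (or ligand exchange of the alcohol at iodine) with loss of the O–H proton triggers strain-driven scission of the C1–C2 bond of 9 to the aryl ketone and a benzylic radical, which is oxidised to cation 10 and alkylates the ketone-bearing ring ortho to the acyl group before rearomatising. The closest known reaction type is the oxidative ring expansion of 1-arylcyclobutanols to 1-tetralones (alkoxy-radical β-scission followed by closure onto the arene), run here with radical–polar crossover. The six-membered ring closes by intramolecular Friedel–Crafts alkylation, a 6-endo closure in which both arene carbons become ring members and all four cyclobutane carbons are kept. The only new stereocentre, C4 of 11, is controlled by the adjacent C3 methyl group: in the chair-like transition state the aryl group lies pseudo-equatorial and anti to it, giving the 3,4-trans product, while C2 and C3 are untouched and C1/C2 of 9 are erased, so every diastereomer of 9 converges. The step needs scission of C1–C2 rather than C1–C4 (secured by the aryl group on C2), closure para to the 3-methoxy group rather than at the flanked position between acyl and methoxy, and ring closure faster than elimination or oxidation of the reversibly formed cyclic oxocarbenium ion (secured by the acidic, non-nucleophilic fluoroalcohol and by keeping the oxidant limiting).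

Step 5
Reactants: 11 (2R,3S,4R)-4-(3,4-dimethoxyphenyl)-6,7-dimethoxy-2,3-dimethyl-3,4-dihydronaphthalen-1(2H)-one
Product: 12 (1R,2R,3S)-1-(3,4-dimethoxyphenyl)-6,7-dimethoxy-2,3-dimethyl-1,2,3,4-tetrahydronaphthalene
Conditions: H2 (4 atm), 10% Pd/C, AcOH, HClO4 (cat.), rt
Reagents that add atoms: none
Why: Hydrogenolysis of the electron-rich aryl ketone through the benzylic alcohol to the methylene group, in which no stereocentre is formed and the three existing ones are not involved.

**Compound list**

1 | 2-(3,4-dimethoxyphenyl)acetyl chloride | COc1ccc(CC(Cl)=O)cc1OC | starting material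
2 | trans-2,5-dimethylpyrrolidine (enantiopure; the SMILES of 2, 3, 5 and 6 omit its configuration) | CC1CCC(C)N1 | starting material
3 | 2-(3,4-dimethoxyphenyl)-1-(trans-2,5-dimethylpyrrolidin-1-yl)ethan-1-one | COc1ccc(CC(=O)N2C(C)CCC2C)cc1OC | intermediate
4 | (E)-but-2-ene | C/C=C/C | starting material
5 | 1-[2-(3,4-dimethoxyphenyl)ethenylidene]-trans-2,5-dimethylpyrrolidin-1-ium triflate | COc1ccc(C=C=[N+]2C(C)CCC2C)cc1OC.[O-]S(=O)(=O)C(F)(F)F | intermediate
6 | 1-[(2R,3R,4R)-2-(3,4-dimethoxyphenyl)-3,4-dimethylcyclobutylidene]-trans-2,5-dimethylpyrrolidin-1-ium triflate | CC2CCC(C)[N+]2=C1[C@H](C)[C@@H](C)[C@@H]1c1ccc(OC)c(OC)c1.[O-]S(=O)(=O)C(F)(F)F | intermediate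
7 | (2R,3R,4R)-2-(3,4-dimethoxyphenyl)-3,4-dimethylcyclobutan-1-one | O=C1[C@H](C)[C@@H](C)[C@@H]1c1ccc(OC)c(OC)c1 | intermediate
8 | (3,4-dimethoxyphenyl)magnesium bromide | COc1ccc([Mg]Br)cc1OC | starting material
9 | (1R,2R,3R,4R)-1,2-bis(3,4-dimethoxyphenyl)-3,4-dimethylcyclobutan-1-ol | COc1ccc(cc1OC)[C@@]1(O)[C@H](C)[C@@H](C)[C@@H]1c1ccc(OC)c(OC)c1 | intermediate
10 | (2S,3R)-1,4-bis(3,4-dimethoxyphenyl)-2,3-dimethyl-4-oxobutan-1-ylium trifluoroacetate | COc1ccc(cc1OC)C(=O)[C@H](C)[C@@H](C)[CH+]c1ccc(OC)c(OC)c1.[O-]C(=O)C(F)(F)F | intermediate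
11 | (2R,3S,4R)-4-(3,4-dimethoxyphenyl)-6,7-dimethoxy-2,3-dimethyl-3,4-dihydronaphthalen-1(2H)-one | COc1ccc([C@@H]2c3cc(OC)c(OC)cc3C(=O)[C@H](C)[C@H]2C)cc1OC | intermediate
12 | (1R,2R,3S)-1-(3,4-dimethoxyphenyl)-6,7-dimethoxy-2,3-dimethyl-1,2,3,4-tetrahydronaphthalene | COc1ccc([C@@H]2c3cc(OC)c(OC)cc3C[C@H](C)[C@H]2C)cc1OC | target

Total step count: 5
Longest linear sequence: 5 steps (1 → 3 → 7 → 9 → 11 → 12)

**Steps most likely to fail**

1. Step 4. Friedel–Crafts closure onto the acyl-deactivated ring may be slow. The cation could then eliminate and re-protonate (scrambling the methyl-bearing carbon next to it), or be trapped by the carbonyl oxygen and over-oxidised towards a furan. The fallback sets out from 9. Ionic deoxygenation (Et3SiH, CF3CO2H, CH2Cl2, −40 °C) should give (1R,2S,3R,4R)-1,2-bis(3,4-dimethoxyphenyl)-3,4-dimethylcyclobutane F1, whose configuration at C1 and C2 is immaterial. This is then isomerised by photoinduced electron transfer (9-mesityl-10-methylacridinium tetrafluoroborate cat., PhSSPh cat., (CF3)2CHOH/CH2Cl2, blue LEDs, −20 °C). The arene radical cation opens the C1–C2 bond to a 1,4-radical cation, the cationic end closes onto the electron-rich, non-acylated ring, and the thiol/disulfide pair returns the hydrogen atom to the benzylic radical. This 1,2-diarylcyclobutane → 1-aryltetralin ring expansion comes back to the route at 12 and makes step 5 unnecessary. Its own weak point is cycloreversion of the radical cation to two alkenes, which would erode enantiopurity; the low temperature is meant to hold that back.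

2. Step 2. Facial discrimination by the auxiliary may be insufficient, and the unactivated alkene may capture the aryl-conjugated keteniminium ion too slowly, so that it self-condenses. The fallback sets out from 1 and replaces auxiliary control by resolution. Dimethylamine should give 2-(3,4-dimethoxyphenyl)-N,N-dimethylacetamide F2. The same Tf2O/collidine cycloaddition with 4 and hydrolysis should give the racemic all-trans cyclobutanone F3. Ketalisation with (R,R)-hydrobenzoin (pyridinium p-toluenesulfonate, benzene, reflux with water removal) should give two diastereomeric ketals that are separated by chromatography or crystallisation: the (R,R)-hydrobenzoin ketal of the (2R,3R,4R)-ketone F4, which is kept, and the (R,R)-hydrobenzoin ketal of the (2S,3S,4S)-ketone F5, which is discarded. Hydrolysis of F4 (aq. HCl, THF) comes back to the route at 7.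

3. Step 5. Acid-promoted enolisation next to the ketone, or ionisation of the intermediate benzylic alcohol and elimination to the 1,2-dihydronaphthalene, could epimerise the adjacent methyl-bearing carbon before the C–O bond is cleaved. The fallback sets out from 11 and avoids cationic intermediates. 1,2-Ethanedithiol with BF3·OEt2 in CH2Cl2 should give (2'R,3'S,4'R)-4'-(3,4-dimethoxyphenyl)-6',7'-dimethoxy-2',3'-dimethyl-3',4'-dihydro-2'H-spiro[1,3-dithiolane-2,1'-naphthalene] F6. Mozingo desulfurisation (Raney Ni, EtOH, reflux) then comes back to the route at 12.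

**Further compounds**

F1 | step 4 | (1R,2S,3R,4R)-1,2-bis(3,4-dimethoxyphenyl)-3,4-dimethylcyclobutane | COc1ccc(cc1OC)[C@@H]1[C@H](C)[C@@H](C)[C@@H]1c1ccc(OC)c(OC)c1
F2 | step 2 | 2-(3,4-dimethoxyphenyl)-N,N-dimethylacetamide | COc1ccc(CC(=O)N(C)C)cc1OC
F3 | step 2 | racemic all-trans-2-(3,4-dimethoxyphenyl)-3,4-dimethylcyclobutan-1-one (both enantiomers) | O=C1[C@H](C)[C@@H](C)[C@@H]1c1ccc(OC)c(OC)c1.O=C1[C@@H](C)[C@H](C)[C@H]1c1ccc(OC)c(OC)c1
F4 | step 2 | (R,R)-hydrobenzoin ketal of (2R,3R,4R)-2-(3,4-dimethoxyphenyl)-3,4-dimethylcyclobutan-1-one | C12(O[C@H](c3ccccc3)[C@@H](c3ccccc3)O2)[C@H](C)[C@@H](C)[C@@H]1c1ccc(OC)c(OC)c1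
F5 | step 2 | (R,R)-hydrobenzoin ketal of (2S,3S,4S)-2-(3,4-dimethoxyphenyl)-3,4-dimethylcyclobutan-1-one | C12(O[C@H](c3ccccc3)[C@@H](c3ccccc3)O2)[C@@H](C)[C@H](C)[C@H]1c1ccc(OC)c(OC)c1
F6 | step 5 | (2'R,3'S,4'R)-4'-(3,4-dimethoxyphenyl)-6',7'-dimethoxy-2',3'-dimethyl-3',4'-dihydro-2'H-spiro[1,3-dithiolane-2,1'-naphthalene] | COc1ccc([C@@H]2c3cc(OC)c(OC)cc3C3(SCCS3)[C@H](C)[C@H]2C)cc1OC
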